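## Retrosynthetic overview
- The O1–C2 bond is disconnected first (retro-oxa-Michael). This opens the target to a fully unprotected bis-phloroglucinol chalcone with the same formula, C30H30O8.
- The Ar–CH2–Ar bridge is disconnected next (ortho-quinone methide plus phloroglucinol carbon). This gives 3'-prenyl-2',4',6'-trihydroxychalcone, formaldehyde and C-methylphloroacetophenone.
- The chalcone comes from benzaldehyde and 3-prenylphloroacetophenone. Both acetophenones come from phloroacetophenone by C-alkylation with prenyl bromide or MeI.
- Ring order: the three benzene rings are bought. The dihydropyranone ring is the only ring made, and it closes in the last step, which also sets C2 as S. Nothing that could racemise C2 follows.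

Assumption: the quinidine-derived thiourea is taken to give 2S; the first run is checked by CD (2S-flavanones show a negative band near 290 nm and a positive band near 330 nm), and if the product is 2R the quinine-derived pseudo-enantiomer is used with nothing else changed.

## Route

Step 1
Reactants: 1 2',4',6'-trihydroxyacetophenone (phloroacetophenone); 2 prenyl bromide (1-bromo-3-methylbut-2-ene)
Product: 3 2',4',6'-trihydroxy-3'-prenylacetophenone
Conditions: KOH (1.05 equiv), H2O, 2 (0.9 equiv) added dropwise, 0 °C → rt, 3 h
Reagents that add atoms: none
Why: This is C-alkylation of an ambident phloroglucinol phenoxide (aromatic prenylation), in which water solvates the oxygen so the soft allylic bromide attacks ring carbon, the equivalence of C3 and C5 in 1 allows only one mono-prenyl isomer, and the slight deficit of 2 limits diprenylation.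

Step 2
Reactants: 3 2',4',6'-trihydroxy-3'-prenylacetophenone; 4 benzaldehyde
Product: 5 (E)-2',4',6'-trihydroxy-3'-prenylchalcone
Conditions: PhCHO (1.5 equiv), 50% aq KOH (20 equiv), EtOH, Ar, rt, 48 h; then ice-cold 2 M HCl to pH 3, fast extraction
Reagents that add atoms: none
Why: This Claisen–Schmidt condensation (aldol addition, then E1cB dehydration) gives the conjugated E-enone under thermodynamic control, and concentrated KOH holds the product as the open polyanion, which has one more ionisable OH than the flavanone, so the chalcone is released only in the cold acid quench.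

Step 3
Reactants: 1 2',4',6'-trihydroxyacetophenone
Product: 6 2',4',6'-trihydroxy-3'-methylacetophenone
Conditions: MeI (1.0 equiv), KOH (1.05 equiv), MeOH–H2O, 0 °C → rt, 12 h
Reagents that add atoms: iodomethane, CI
Why: This is C-methylation of the phloroglucinol phenoxide, the same ambident-anion C-alkylation as in step 1, where the equivalent C3 and C5 positions give one mono-methyl isomer and one equivalent each of base and MeI holds back di- and gem-dimethylation, whose products are removed by crystallisation.

Step 4
Reactants: 5 (E)-2',4',6'-trihydroxy-3'-prenylchalcone; 6 2',4',6'-trihydroxy-3'-methylacetophenone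
Product: 9 (E)-5'-(3-acetyl-2,4,6-trihydroxy-5-methylbenzyl)-2',4',6'-trihydroxy-3'-prenylchalcone, via 3'-(hydroxymethyl)-2',4',6'-trihydroxy-5'-methylacetophenone 7 (not isolated), via ortho-quinone methide 4-acetyl-3,5-dihydroxy-2-methyl-6-methylidenecyclohexa-2,4-dien-1-one 8 (not isolated)
Conditions: 6 (3 equiv), 37% aq CH2O (2 equiv), 2 M KOH, H2O–MeOH, Ar, 0 °C, 1 h; then ice-cold 2 M HCl to pH 3
Reagents that add atoms: formaldehyde, C=O
Why: This is the classical formaldehyde methylene-bridging of acylphloroglucinols (hydroxymethylation, E1cB loss of hydroxide to the ortho-quinone methide, then Michael addition of the second ring), in which each partner has a single free ring carbon, the threefold excess of cheap 6 moves the statistical pairing to about 75% cross-product based on 5, and the strong alkali keeps the chalcone open.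

Step 5
Reactants: 9 (E)-5'-(3-acetyl-2,4,6-trihydroxy-5-methylbenzyl)-2',4',6'-trihydroxy-3'-prenylchalcone
Product: 10 (2S)-8-(3-acetyl-2,4,6-trihydroxy-5-methylbenzyl)-5,7-dihydroxy-6-prenylflavanone (target)
Conditions: 9-amino(9-deoxy)-epi-quinidine N'-[3,5-bis(trifluoromethyl)phenyl]thiourea (15 mol %), CH2Cl2–PhMe 1:1, 0.02 M, Ar, −20 °C, 48 h; AcOH quench at −20 °C, short silica plug
Reagents that add atoms: none
Why: Proposed new method: a chalcone-isomerase-like enantioselective 6-endo-trig intramolecular oxa-Michael addition on the unprotected bridged chalcone, in which the quinuclidine nitrogen deprotonates the bridge-side 6'-OH (the more acidic ortho hydroxyl because its phenoxide is held by an O–H···O− bond from the neighbouring ring, as in 2,2'-methylenebisphenols, and therefore also the faster-closing one since βnuc < 1), the prenyl-side 2'-OH keeps its activating chelate to C=O and becomes the 5-OH, the thiourea N–H pair binds that chelated carbonyl so the phenoxide adds to one enone face to set C2 as S before the ammonium protonates the enolate, and the low temperature and apolar medium suppress both the uncatalysed closure and the retro-reaction that would scramble C2 and the 6/8 pattern; the closest known reaction types are the cinchona-alkaloid- and cinchona-thiourea-catalysed asymmetric cyclisation of 2'-hydroxychalcones (and their α-ester-activated analogues) to flavanones, and the non-asymmetric flavanone closure of rottlerin-type bridged chalcones through a bridge-flanked hydroxyl.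

## Compound list
1 | 2',4',6'-trihydroxyacetophenone | CC(=O)c1c(O)cc(O)cc1O | starting material
2 | prenyl bromide | CC(C)=CCBr | starting material
3 | 2',4',6'-trihydroxy-3'-prenylacetophenone | CC(=O)c1c(O)cc(O)c(CC=C(C)C)c1O | intermediate
4 | benzaldehyde | O=Cc1ccccc1 | starting material
5 | (E)-2',4',6'-trihydroxy-3'-prenylchalcone | O=C(/C=C/c1ccccc1)c1c(O)cc(O)c(CC=C(C)C)c1O | intermediate
6 | 2',4',6'-trihydroxy-3'-methylacetophenone | CC(=O)c1c(O)cc(O)c(C)c1O | intermediate
7 | 3'-(hydroxymethyl)-2',4',6'-trihydroxy-5'-methylacetophenone (not isolated) | CC(=O)c1c(O)c(C)c(O)c(CO)c1O | intermediate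
8 | 4-acetyl-3,5-dihydroxy-2-methyl-6-methylidenecyclohexa-2,4-dien-1-one, ortho-quinone methide (not isolated) | C=C1C(=O)C(C)=C(O)C(C(C)=O)=C1O | intermediate
9 | (E)-5'-(3-acetyl-2,4,6-trihydroxy-5-methylbenzyl)-2',4',6'-trihydroxy-3'-prenylchalcone | CC(=O)c1c(O)c(C)c(O)c(Cc2c(O)c(CC=C(C)C)c(O)c(C(=O)/C=C/c3ccccc3)c2O)c1O | intermediate
10 | (2S)-8-(3-acetyl-2,4,6-trihydroxy-5-methylbenzyl)-5,7-dihydroxy-6-prenylflavanone | CC(=O)c1c(O)c(C)c(O)c(Cc2c(O)c(CC=C(C)C)c(O)c3c2O[C@H](c2ccccc2)CC3=O)c1O | target

Total step count: 5. Longest linear sequence: 4 (1 → 3 → 5 → 9 → 10).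

## Steps most likely to fail

**Step 5.**
- Risks: closure through the prenyl-side hydroxyl would give the 6-benzyl-8-prenyl isomer. The ee may also be only moderate on a substrate carrying six free phenols.
- Recovery: mis-closed material is not lost, because cold 2 M KOH followed by a cold acid quench reopens it to 9.
- Fallback: it sets out from 5 and comes back at 10. Chalcone 5 is cyclised with the same catalyst class. 3'-Prenyl-2',4',6'-trihydroxychalcones close mainly through the unhindered 6'-OH, so this gives (2S)-5,7-dihydroxy-6-prenylflavanone F1.
- In F1, C8 is the only free ring carbon. The bridge is then built last in acid, where C2 does not epimerise: 6 (3 equiv), aq CH2O and catalytic HCl in EtOH at 0 °C, running through 7 and 8 to 10.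

**Step 2.**
- Risk: the acetyl group of the unprotected polyanion enolises poorly, so conversion may be low, and part of the product may close to flavanone during work-up.
- Fallback: it sets out from 3 and comes back at 5. MOMCl and iPr2NEt in CH2Cl2 at 0 °C mask the two unchelated hydroxyls, giving 2'-hydroxy-4',6'-bis(methoxymethoxy)-3'-prenylacetophenone F2.
- Ordinary KOH/EtOH condensation with 4 then gives (E)-2'-hydroxy-4',6'-bis(methoxymethoxy)-3'-prenylchalcone F3. Brief HCl/MeOH at rt removes both acetals to release 5.

**Step 4.**
- Risk: homodimers form, and base-mediated exchange of the bridge may erode the cross-product.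
- Fallback: it sets out from 6 and comes back at 9 through 8. Compound 6 is condensed with aq CH2O and sodium p-toluenesulfinate in HCO2H/EtOH–H2O. This gives the crystalline quinone-methide precursor 2',4',6'-trihydroxy-3'-methyl-5'-(tosylmethyl)acetophenone F4.
- One equivalent of F4 is added to 5 (1.1 equiv) in 2 M KOH at 0 °C. It loses sulfinate at once to give 8, and the chalcone polyanion, the only carbon nucleophile present, traps it. The coupling is therefore directional rather than statistical.

## Further compounds
F1 | step 5 | (2S)-5,7-dihydroxy-6-prenylflavanone | CC(C)=CCc1c(O)cc2O[C@H](c3ccccc3)CC(=O)c2c1O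
F2 | step 2 | 2'-hydroxy-4',6'-bis(methoxymethoxy)-3'-prenylacetophenone | CC(=O)c1c(OCOC)cc(OCOC)c(CC=C(C)C)c1O
F3 | step 2 | (E)-2'-hydroxy-4',6'-bis(methoxymethoxy)-3'-prenylchalcone | O=C(/C=C/c1ccccc1)c1c(OCOC)cc(OCOC)c(CC=C(C)C)c1O
F4 | step 4 | 2',4',6'-trihydroxy-3'-methyl-5'-(tosylmethyl)acetophenone | CC(=O)c1c(O)c(C)c(O)c(CS(=O)(=O)c2ccc(C)cc2)c1O
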